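**Abbreviations:** TBS = tert-butyldimethylsilyl, TMS = trimethylsilyl, Piv = pivaloyl. Flavonoid numbering (O1, C2, C3, C4, C4a, C5–C8, C8a; rings A, B, C) is used for the target and for the "future" positions of intermediates.

## Analysis of the target

The target 18 is a dihydroflavonol: a chroman-4-one (ring A fused to the pyranone ring C) with a 4-hydroxy-3-methoxyphenyl ring B on C2 and a hydroxyl on C3. Ring A carries a chelated 5-OH, a 7-OMe and a prenyl group on C8, next to the ring oxygen O1. C2 and C3 are adjacent, both R, and trans, with the aryl and hydroxyl groups diequatorial on the half-chair of ring C. C3–H is α to the ketone and epimerises under base. The O1–C2 bond opens under base by β-elimination to a chalcone, which racemises C2, and a free 4'-OH opens a second path through a quinone methide. The prenyl alkene does not tolerate electrophilic oxidants or strong acid, and ring A is electron-rich. The difficulty is therefore to set two contiguous stereocentres at the hydroxy-ketone oxidation level without base or oxidant near the prenyl group, and to make O1 the oxygen that flanks the prenyl group and not the 5-oxygen. The strategy rests on one feature: C2 is an acetal-level benzylic carbon bonded to O1, C3 is the enolisable α-carbon of the C4 ketone, and the two are held ortho to each other on ring A through O1–C8a and C4–C4a.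

## Retrosynthetic reasoning

**18 to 17 (three O–Si bonds).** The three hydroxyls are masked as one kind of silyl ether, so a single acidic, non-basic desilylation ends the route. Nothing else changes after the stereocentres are in place.

**17 to 15 through 16 (C2–C3).** This bond joins the two stereocentres, and its two ends have natural and opposite polarity. C2 becomes the carbon of an aryl-oxocarbenium ion 16, and C3 is the nucleophilic carbon of an enol silane. Cutting here removes ring C and both stereocentres at once, and the precursor 15 has no stereocentre that matters. Cutting O1–C2 or C3–C4 instead would leave a stereocentre to be made separately. The leaving group on the acetal carbon of 15 is a pivaloyloxy group. With a simple alkoxy group, the ring A aryloxide would be the better leaving group under acid and ring A would be cut off. A carboxylate leaves before an aryloxide, so ionisation gives 16 with ring A still attached. The forward step must choose one face of the planar cation, which a confined chiral anion paired with 16 should do, and must give the trans relation.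

**15 to 13 through 14 (enol O–Si bond).** The enol silane comes from the α-silyloxy ketone 13 by kinetic deprotonation and silyl trapping. The forward step must give the Z isomer, in which the silyloxy group on C3 lies trans to ring A.

**13 to 9 and 11 through 12 (O1–C2).** The acetal C–O bond to ring A is cut, giving phenol 9 and aldehyde 11 as two fragments of similar size. The aldehyde is activated as the α-chloro ester 12. In 9 the 5-oxygen is already silylated, so only the prenyl-flanked oxygen can become O1.

**11 to 10.** Silylation of the phenol of vanillin 10.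

**9 to 7 through 8 (C8–prenyl bond).** An aromatic Claisen rearrangement of the 1,1-dimethylallyl ether 7 has only one free ortho position, the future C8. It delivers the linear prenyl group there and frees the oxygen that carried the allyl unit. Regiochemistry and oxygen differentiation are settled in the same step.

**7 to 6, 6 to 4 through 5, 4 to 3 (alkene from alkyne, C3–O bond, silylation).** The C3 oxygen is introduced by Rubottom oxidation of enol ether 4 while the future prenyl group is still a terminal alkyne, which a peracid ignores. Semi-hydrogenation of 6 then gives 7. Silylation of 3 gives the enol ether and protects the future 5-oxygen in one operation.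

**3 to 1 and 2.** The symmetric ketone 1 is desymmetrised by mono-etherification with the tertiary propargylic chloride 2. The second hydroxyl is hydrogen-bonded to the ketone and stays free.

## Alternatives that were turned down

**Alternative 1: epoxidation of a flav-3-ene.** The C3–O and C4–O bonds are disconnected back to the C3=C4 alkene of the 2-aryl-2H-chromene A1. In the forward step Mn(salen)Cl with NaOCl would epoxidise this alkene anti to the C2 aryl group and give epoxide A2. In its favour, chromene epoxidation with chiral manganese salen complexes is one of the most dependable asymmetric oxidations, and a cis-alkene conjugated to ring A is its ideal substrate. On the reliability of the stereo-defining reaction it is stronger than the chosen route. Against it for this target: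
- C2 must already be set in A1 by a separate asymmetric step, or half the material is lost in a resolution.
- The oxo-manganese oxidant also attacks the trisubstituted prenyl alkene.
- A2 carries two donor oxygens on ring A and ionises very easily at C4.
- Opening at C4 and oxidation of the C4 carbinol to the ketone are still needed after the key step.

The chosen strategy sets both centres at the final oxidation level in one step and never exposes the prenyl alkene to an oxidant.

**Alternative 2: pinacol closure of C3–C4.** The C3–C4 bond is disconnected to the dialdehyde A3. SmI2 would reduce the ring A aldehyde to a ketyl that adds to the tethered α-aryloxy aldehyde and closes ring C as the cis diol A4. In its favour, A3 is assembled convergently through O1, and ketyl cyclisations to six-membered cis diols are well known. Against it: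
- The α-aryl-α-aryloxy aldehyde of A3 is doubly activated at C2 and racemises easily.
- SmI2 cleaves α-oxygenated carbonyl compounds reductively, so loss of the ring A aryloxide competes with cyclisation.
- C2 again needs its own asymmetric step.
- The benzylic C4 carbinol of A4 must then be oxidised selectively beside the C3 carbinol and the prenyl group.

It is longer and carries a fragmentation risk that the chosen route does not have.

**Alternative 3: SNAr closure of O1–C8a.** The aryl ether bond O1–C8a is disconnected to the open-chain fluoro keto diol monosilyl ether A5. Its C2 alkoxide would displace fluoride ortho to the ketone with retention at both centres and give A6. In its favour, both stereocentres can be set in the open chain by established asymmetric methods, and the ring closure is a known reaction class that creates no stereocentre. On precedent it is stronger than the chosen route. Against it: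
- Ring A is electron-rich, and the fluorine is flanked by the prenyl group and activated by a single carbonyl.
- The alkoxide of a β-hydroxy ketone can undergo retro-aldol cleavage of C2–C3 and epimerise C3 under the basic conditions.
- The fluorinated, prenylated ring A building block needs a long synthesis.

The chosen strategy offers a non-basic ring closure, a convergent O-alkylation and catalytic control of both centres.

Key step: step 9

Assumption: the sense of induction of the confined acid in step 9 cannot be predicted from first principles. "Matched antipode" means the catalyst enantiomer that lets C3 add to the Si face of C2, to be found by one trial with each antipode.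

## Route

Step 1
Reactants: 1 1-(2,6-dihydroxy-4-methoxyphenyl)ethanone; 2 3-chloro-3-methylbut-1-yne
Product: 3 1-[2-hydroxy-4-methoxy-6-(2-methylbut-3-yn-2-yloxy)phenyl]ethanone
Conditions: CuCl2·2H2O (1 mol%), DBU, MeCN, 0 °C
Reagents that add atoms: none
Why: Copper-catalysed propargylic etherification of a phenoxide through a copper acetylide. Ketone 1 is symmetric, so either hydroxyl gives 3, and the remaining hydroxyl is hydrogen-bonded to the ketone, which should hold the reaction at the mono-ether.

Step 2
Reactants: 3
Product: 4 1-[2-(TBS-oxy)-4-methoxy-6-(2-methylbut-3-yn-2-yloxy)phenyl]-1-(TBS-oxy)ethene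
Conditions: TBSOTf, Et3N, CH2Cl2, 0 °C to rt
Reagents that add atoms: tert-butyldimethylsilyl triflate, CC(C)(C)[Si](C)(C)OS(=O)(=O)C(F)(F)F
Why: Soft enolisation with a silyl triflate and an amine silylates the chelated phenol and converts the methyl ketone into its only possible silyl enol ether.

Step 3
Reactants: 4
Product: 6 2-(TBS-oxy)-1-[2-(TBS-oxy)-4-methoxy-6-(2-methylbut-3-yn-2-yloxy)phenyl]ethanone, via silyloxy epoxide 5 (not isolated)
Conditions: mCPBA, CH2Cl2, −20 °C to rt
Reagents that add atoms: 3-chloroperbenzoic acid, OOC(=O)c1cccc(Cl)c1
Why: Rubottom oxidation. The peracid epoxidises the electron-rich enol ether far faster than the terminal alkyne or the arene, and epoxide 5 opens with 1,4-silyl migration to the α-silyloxy ketone.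

Step 4
Reactants: 6
Product: 7 2-(TBS-oxy)-1-[2-(TBS-oxy)-4-methoxy-6-(2-methylbut-3-en-2-yloxy)phenyl]ethanone
Conditions: H2 (1 atm), Pd/CaCO3 poisoned with Pb(OAc)2 (Lindlar catalyst), quinoline, EtOAc, rt
Reagents that add atoms: none
Why: Lindlar semi-hydrogenation of the terminal alkyne to the vinyl group; the poisoned catalyst leaves the ketone and the silyl ethers alone.

Step 5
Reactants: 7
Product: 9 2-(TBS-oxy)-1-[6-(TBS-oxy)-2-hydroxy-4-methoxy-3-(3-methylbut-2-en-1-yl)phenyl]ethanone, via ortho-dienone 8 (not isolated)
Conditions: toluene, 110 °C
Reagents that add atoms: none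
Why: Aromatic Claisen rearrangement of the 1,1-dimethylallyl aryl ether. The only free ortho position is the future C8, so the allyl unit arrives there with allylic transposition as the linear prenyl group, and dienone 8 tautomerises to the phenol. The oxygen that carried the allyl unit is left free next to the prenyl group and becomes O1.

Step 6
Reactants: 10 vanillin (4-hydroxy-3-methoxybenzaldehyde)
Product: 11 4-(TBS-oxy)-3-methoxybenzaldehyde
Conditions: TBSCl, imidazole, DMF, rt
Reagents that add atoms: tert-butyldimethylsilyl chloride, CC(C)(C)[Si](C)(C)Cl
Why: Standard silylation of a phenol with a silyl chloride and imidazole.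

Step 7
Reactants: 9; 11
Product: 13 {2-[(TBS-oxy)acetyl]-3-(TBS-oxy)-5-methoxy-6-(3-methylbut-2-en-1-yl)phenoxy}[4-(TBS-oxy)-3-methoxyphenyl]methyl pivalate (racemic), via α-chlorobenzyl pivalate 12 (not isolated)
Conditions: 11 (slight excess), PivCl, ZnCl2 (2 mol%), CH2Cl2, 0 °C; added to 9, NaH, THF–DMF, −40 to 0 °C
Reagents that add atoms: pivaloyl chloride, CC(C)(C)C(=O)Cl
Why: An acyl chloride adds across the aldehyde C=O under ZnCl2 catalysis to give the α-chloroalkyl ester 12. The sodium phenoxide of 9 is then alkylated at the benzylic carbon in an SN1-like O-alkylation (acyloxyalkylation, as in the formation of pivaloyloxymethyl ethers), and the bulky pivaloyl group disfavours attack at the acyl carbon. The new acetal centre is racemic and is erased in step 9.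

Step 8
Reactants: 13
Product: 15 Z enol silane of 13 with TMS on the C4 oxygen (racemic at the acetal carbon), via lithium Z-enolate 14 (not isolated)
Conditions: LiN(SiMe3)2, Me3SiCl (present from the start), THF, −78 °C
Reagents that add atoms: chlorotrimethylsilane, C[Si](C)(C)Cl
Why: Kinetic enolisation with in situ silyl trapping. The twisted, di-ortho-substituted aryl group should force the silyloxy substituent cis to the enolate oxygen (Z), as with aryl ethyl ketones, and the hindered pivalate should not be attacked at −78 °C.

Step 9
Reactants: 15
Product: 17 (2R,3R)-3,5-bis(TBS-oxy)-2-[4-(TBS-oxy)-3-methoxyphenyl]-7-methoxy-8-(3-methylbut-2-en-1-yl)chroman-4-one, via aryl-oxocarbenium ion 16 (not isolated)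
Conditions: N-triflyl imidodiphosphorimidate (IDPi) acid from two 3,3'-diaryl-BINOL units, matched antipode (3 mol%), toluene, −60 °C; Et3N quench
Reagents that add atoms: none
Why: Proposed new method: the acid is silylated at the outset by a trace of 15, and the resulting pair of silylium ion and chiral anion transfers Me3Si+ to the pivalate carbonyl, so that Me3SiOPiv departs and the E aryl-oxocarbenium ion 16 (C2=O1+, stabilised by O1 and by the 4-silyloxyphenyl ring B) is left inside the pocket of the confined anion. C3 of the Z enol silane then adds to C2, and the Me3Si group on the C4 oxygen returns to the anion and carries the chain. The closest known reactions are silylium-based counteranion-directed Mukaiyama additions of enol silanes to oxocarbenium ions made from acetoxy acetals, and confined-acid Prins cyclisations; a chroman-4-one ring closed between an aryl-oxocarbenium carbon and an α-silyloxy enol silane has no precedent. Ring C forms by a 6-endo-trig closure onto C2=O1+ in which the C3=C4 enol double bond also lies inside the new ring (6-enolendo). C2 is controlled by the chiral anion, which has to cover the Re face of the planar cation so that C3 bonds to the Si face (2R); the racemic acetal carbon of 15 is erased on ionisation, so both epimers of 15 converge. C3 is controlled relative to C2 by a half-chair-like transition state in which the substituents that point away from the forming ring on both termini (ring B on the E cation, the silyloxy group on the Z enol silane) become equatorial, so that C2 meets the Re face of C3 and the 2,3-trans (3R) product results. The step needs ionisation at the acyloxy and not the aryloxy oxygen (secured by the more Lewis-basic ester carbonyl and the much better carboxylate leaving group), attack by the enol silane and not by the C8 prenyl alkene (secured by the far higher nucleophilicity of the enol silane) and no uncatalysed background closure (secured by the low temperature and the exclusion of free protic acid).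

Step 10
Reactants: 17
Product: 18 (2R,3R)-3,5-dihydroxy-2-(4-hydroxy-3-methoxyphenyl)-7-methoxy-8-(3-methylbut-2-en-1-yl)chroman-4-one
Conditions: HF·pyridine, pyridine, THF, 0 °C to rt
Reagents that add atoms: none
Why: Fluoride cleavage of the two aryl silyl ethers and the secondary silyl ether under mildly acidic, non-basic conditions, which should keep ring C closed and C3 unepimerised. The prenyl group has no free ortho phenol and cannot cyclise.

## Compound list

1 | 1-(2,6-dihydroxy-4-methoxyphenyl)ethanone | CC(=O)c1c(O)cc(OC)cc1O | starting material
2 | 3-chloro-3-methylbut-1-yne | CC(C)(Cl)C#C | starting material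
3 | 1-[2-hydroxy-4-methoxy-6-(2-methylbut-3-yn-2-yloxy)phenyl]ethanone | CC(=O)c1c(O)cc(OC)cc1OC(C)(C)C#C | intermediate
4 | 1-[2-(TBS-oxy)-4-methoxy-6-(2-methylbut-3-yn-2-yloxy)phenyl]-1-(TBS-oxy)ethene | C=C(O[Si](C)(C)C(C)(C)C)c1c(O[Si](C)(C)C(C)(C)C)cc(OC)cc1OC(C)(C)C#C | intermediate
5 | 2-aryl-2-(TBS-oxy)oxirane from 4 (racemic, not isolated) | CC(C)(C)[Si](C)(C)OC1(CO1)c1c(O[Si](C)(C)C(C)(C)C)cc(OC)cc1OC(C)(C)C#C | intermediate
6 | 2-(TBS-oxy)-1-[2-(TBS-oxy)-4-methoxy-6-(2-methylbut-3-yn-2-yloxy)phenyl]ethanone | CC(C)(C)[Si](C)(C)OCC(=O)c1c(O[Si](C)(C)C(C)(C)C)cc(OC)cc1OC(C)(C)C#C | intermediate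
7 | 2-(TBS-oxy)-1-[2-(TBS-oxy)-4-methoxy-6-(2-methylbut-3-en-2-yloxy)phenyl]ethanone | CC(C)(C)[Si](C)(C)OCC(=O)c1c(O[Si](C)(C)C(C)(C)C)cc(OC)cc1OC(C)(C)C=C | intermediate
8 | 6-prenylcyclohexa-2,4-dienone from 7 (racemic, not isolated) | CC(C)(C)[Si](C)(C)OCC(=O)C1=C(O[Si](C)(C)C(C)(C)C)C=C(OC)C(CC=C(C)C)C1=O | intermediate
9 | 2-(TBS-oxy)-1-[6-(TBS-oxy)-2-hydroxy-4-methoxy-3-(3-methylbut-2-en-1-yl)phenyl]ethanone | CC(C)(C)[Si](C)(C)OCC(=O)c1c(O)c(CC=C(C)C)c(OC)cc1O[Si](C)(C)C(C)(C)C | intermediate
10 | vanillin | COc1cc(C=O)ccc1O | starting material
11 | 4-(TBS-oxy)-3-methoxybenzaldehyde | COc1cc(C=O)ccc1O[Si](C)(C)C(C)(C)C | intermediate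
12 | chloro[4-(TBS-oxy)-3-methoxyphenyl]methyl pivalate (racemic, not isolated) | COc1cc(C(Cl)OC(=O)C(C)(C)C)ccc1O[Si](C)(C)C(C)(C)C | intermediate
13 | pivaloyloxy acetal of ring B on the ring A phenol oxygen, α-silyloxy ketone (racemic) | COc1cc(C(OC(=O)C(C)(C)C)Oc2c(CC=C(C)C)c(OC)cc(O[Si](C)(C)C(C)(C)C)c2C(=O)CO[Si](C)(C)C(C)(C)C)ccc1O[Si](C)(C)C(C)(C)C | intermediate
14 | lithium Z-enolate of 13 (not isolated) | COc1cc(C(OC(=O)C(C)(C)C)Oc2c(CC=C(C)C)c(OC)cc(O[Si](C)(C)C(C)(C)C)c2/C(O[Li])=C/O[Si](C)(C)C(C)(C)C)ccc1O[Si](C)(C)C(C)(C)C | intermediate
15 | Z enol silane of 13, TMS on the C4 oxygen (racemic at the acetal carbon) | COc1cc(C(OC(=O)C(C)(C)C)Oc2c(CC=C(C)C)c(OC)cc(O[Si](C)(C)C(C)(C)C)c2/C(O[Si](C)(C)C)=C/O[Si](C)(C)C(C)(C)C)ccc1O[Si](C)(C)C(C)(C)C | intermediate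
16 | E aryl-oxocarbenium ion, paired with the catalyst anion (not isolated) | COc1cc(/C=[O+]/c2c(CC=C(C)C)c(OC)cc(O[Si](C)(C)C(C)(C)C)c2/C(O[Si](C)(C)C)=C/O[Si](C)(C)C(C)(C)C)ccc1O[Si](C)(C)C(C)(C)C | intermediate
17 | (2R,3R)-3,5-bis(TBS-oxy)-2-[4-(TBS-oxy)-3-methoxyphenyl]-7-methoxy-8-(3-methylbut-2-en-1-yl)chroman-4-one | COc1cc([C@H]2Oc3c(CC=C(C)C)c(OC)cc(O[Si](C)(C)C(C)(C)C)c3C(=O)[C@@H]2O[Si](C)(C)C(C)(C)C)ccc1O[Si](C)(C)C(C)(C)C | intermediate
18 | (2R,3R)-3,5-dihydroxy-2-(4-hydroxy-3-methoxyphenyl)-7-methoxy-8-(3-methylbut-2-en-1-yl)chroman-4-one | COc1cc([C@H]2Oc3c(CC=C(C)C)c(OC)cc(O)c3C(=O)[C@@H]2O)ccc1O | target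

## Step count and least certain steps

Total: 10 steps. Longest linear sequence: 9 steps (steps 1–5 and 7–10).

**Step 9 (key step, the one that bears the label Proposed new method).** Several things may go wrong. The loosely paired, highly stabilised cation may be attacked on both faces, which would give poor facial selectivity. A boat-like closure would give the 2,3-cis isomer. Adventitious water may intercept the cation and hydrolyse the acetal. The prenyl alkene may capture the cation in a Prins reaction. Fallback by known chemistry, setting out from phenol 9 and aldehyde 11: LiN(SiMe3)2 (2.2 equiv) and Me3SiCl convert 9 into the aryl TMS ether and Z enol silane F1. An intermolecular enantioselective Mukaiyama aldol addition of F1 to 11 (SiCl4, chiral binaphthyldiamine-derived bisphosphoramide, CH2Cl2, −78 °C, aqueous work-up) should give the syn aldol with free phenol F2. A Mitsunobu etherification (PPh3, DIAD, THF) then closes O1–C2 with inversion at the benzylic carbon and comes back to the route at 17.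

**Step 7.** The phenoxide may attack the acyl carbon of 12 (acyl transfer, which returns the aldehyde), and the very ionisable acetal may be lost on work-up. Fallback, setting out from 11 and 9: reduction of 11 (NaBH4, MeOH) gives the benzyl alcohol F3, and CBr4 with PPh3 gives the benzyl bromide F4. This alkylates 9 (K2CO3, DMF) to the benzyl aryl ether F5. Oxidation of the electron-rich benzylic position with DDQ in the presence of pivalic acid (CH2Cl2, 4 Å sieves) should trap the cation as the pivaloyloxy acetal and come back at 13.

**Step 8.** Exposure of the acetal to the amide base may cause loss of the pivalate or silyl scrambling between the two oxygens on C3 and C4, and an E/Z mixture would erode the trans selectivity of step 9. Fallback, setting out from 9: double deprotonation with KN(SiMe3)2 (2.1 equiv, THF, −78 °C) and one equivalent of Me3SiCl should silylate the more basic enolate oxygen and leave the potassium phenoxide enol silane F6. This is alkylated in the same flask with chloro ester 12 and comes back at 15, so the acetal never meets the base.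

**Step 1.** Double etherification, a sluggish reaction of the hydrogen-bonded phenol, or premature cyclisation of the aryl propargyl ether to a 2,2-dimethylchromene may occur. Fallback, setting out from 1: the tertiary allylic carbonate F7 (from 2-methylbut-3-en-2-ol and di-tert-butyl dicarbonate) and Pd(PPh3)4 (zerovalent palladium, THF, 0 °C) give the 1,1-dimethylallyl ether F8 directly through a π-allyl complex. Silylation as in step 2 gives the bis-silyl compound F9. Rubottom oxidation as in step 3, with one equivalent of peracid at −20 °C so that the monosubstituted alkene is spared, comes back at 7.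

## Further compounds

F1 | step 9 | aryl TMS ether and Z enol silane of 9 | C[Si](C)(C)Oc1c(CC=C(C)C)c(OC)cc(O[Si](C)(C)C(C)(C)C)c1/C(O[Si](C)(C)C)=C/O[Si](C)(C)C(C)(C)C
F2 | step 9 | (2R,3S)-2-(TBS-oxy)-3-hydroxy-1-[6-(TBS-oxy)-2-hydroxy-4-methoxy-3-(3-methylbut-2-en-1-yl)phenyl]-3-[4-(TBS-oxy)-3-methoxyphenyl]propan-1-one | COc1cc([C@H](O)[C@@H](O[Si](C)(C)C(C)(C)C)C(=O)c2c(O)c(CC=C(C)C)c(OC)cc2O[Si](C)(C)C(C)(C)C)ccc1O[Si](C)(C)C(C)(C)C
F3 | step 7 | [4-(TBS-oxy)-3-methoxyphenyl]methanol | COc1cc(CO)ccc1O[Si](C)(C)C(C)(C)C
F4 | step 7 | 4-(TBS-oxy)-3-methoxybenzyl bromide | COc1cc(CBr)ccc1O[Si](C)(C)C(C)(C)C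
F5 | step 7 | 4-(TBS-oxy)-3-methoxybenzyl ether of phenol 9 | COc1cc(COc2c(CC=C(C)C)c(OC)cc(O[Si](C)(C)C(C)(C)C)c2C(=O)CO[Si](C)(C)C(C)(C)C)ccc1O[Si](C)(C)C(C)(C)C
F6 | step 8 | potassium phenoxide of the Z enol silane of 9 (not isolated) | [K]Oc1c(CC=C(C)C)c(OC)cc(O[Si](C)(C)C(C)(C)C)c1/C(O[Si](C)(C)C)=C/O[Si](C)(C)C(C)(C)C
F7 | step 1 | tert-butyl 2-methylbut-3-en-2-yl carbonate | CC(C)(C)OC(=O)OC(C)(C)C=C
F8 | step 1 | 1-[2-hydroxy-4-methoxy-6-(2-methylbut-3-en-2-yloxy)phenyl]ethanone | CC(=O)c1c(O)cc(OC)cc1OC(C)(C)C=C
F9 | step 1 | 1-[2-(TBS-oxy)-4-methoxy-6-(2-methylbut-3-en-2-yloxy)phenyl]-1-(TBS-oxy)ethene | C=C(O[Si](C)(C)C(C)(C)C)c1c(O[Si](C)(C)C(C)(C)C)cc(OC)cc1OC(C)(C)C=C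
A1 | alternative 1 | 2-aryl-2H-chromene (flav-3-ene) with 5- and 4'-MOM ethers and the C2 configuration of the target | COc1cc([C@H]2Oc3c(CC=C(C)C)c(OC)cc(OCOC)c3C=C2)ccc1OCOC
A2 | alternative 1 | 2,3-trans-3,4-epoxyflavan, bis-MOM ether | COc1cc([C@H]2Oc3c(CC=C(C)C)c(OC)cc(OCOC)c3[C@@H]4O[C@@H]42)ccc1OCOC
A3 | alternative 2 | ring A aldehyde carrying the α-aryloxy arylacetaldehyde on its phenol oxygen, bis-MOM ether | COc1cc([C@H](C=O)Oc2c(CC=C(C)C)c(OC)cc(OCOC)c2C=O)ccc1OCOC
A4 | alternative 2 | 2,3-trans-3,4-cis-flavan-3,4-diol, bis-MOM ether | COc1cc([C@H]2Oc3c(CC=C(C)C)c(OC)cc(OCOC)c3[C@H](O)[C@@H]2O)ccc1OCOC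
A5 | alternative 3 | anti 2-fluoroaryl keto diol, C3 TBS ether, bis-MOM ether | COc1cc([C@@H](O)[C@@H](O[Si](C)(C)C(C)(C)C)C(=O)c2c(F)c(CC=C(C)C)c(OC)cc2OCOC)ccc1OCOC
A6 | alternative 3 | 3-O-TBS-5,4'-di-O-MOM ether of the target | COc1cc([C@H]2Oc3c(CC=C(C)C)c(OC)cc(OCOC)c3C(=O)[C@@H]2O[Si](C)(C)C(C)(C)C)ccc1OCOC
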